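All runs come from a simulation with constants of no real substance; scatter was added.

Percent of the L charged is the unit in which these runs can be laid over one another.

| setting | maple | birch | flask |
|---|---|---|---|
| L | 1.4 mM | 2.2 mM | 1.0 mM |
| G | 0.19 mM (held) | 0.19 mM (held) | 0.19 mM (held) |
| remark | run made earlier | run made earlier |  |
| time |  |  | 30 min |

- maple (time / min: J / %, Q / %): 3.00: 51.7, 5.6; 5.00: 48.3, 7.6; 10.0: 44.3, 14.9; 20.0: 39.8, 25.3; 40.0: 34.2, 38.9
- birch (time / min: J / %, Q / %): 8.00: 46.0, 12.4; 15.0: 43.8, 19.8; 20.0: 38.2, 24.6; 30.0: 34.4, 33.7; 40.0: 32.9, 39.0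

(each reading ± 1 percentage point)

- ratio of J to Q at 1.5 s
- ratio of J to Q at 30 min

- at the start none of Z is dissolved
- on the list of suspects stand: G <-> Z; Z -> X; L + Z <-> Q; L + Z <-> J

At 20.0 min, maple and birch read Q 25.3 % and 24.6 %, and at 40.0 min they read 38.9 % and 39.0 %, though birch holds 1.57 times the L of maple. Those gaps lie within the scatter of 1 percentage point, so I read both curves as pseudo-first-order in L, with percentages that do not move with the charge. But then the late question needs no model, since birch was read at 30.0 min, the asked time. I carry ρ = 1.02, the charge-free ratio, J over Q read in birch at that time. It is a reading and carries the scatter of its two values. For 1.5 s I have no reading: the earliest, at 3.00 min, gives J over Q of 9.23, and I commit to no number there.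

The forecast gives 80 (from 20 to 500) and, a little above my ρ, 1.05 (from 0.95 to 1.17), holding that “J is the kinetic product”.

The flask gives 78.3 and 1.05, the second 0.0300 above ρ.

    G ⇌ Z, rate k1*(csat - [Z]) (kL = 6.60 /s)
    Z → X (k = 0.0190 /s)
    L + Z ⇌ Q (K = 14000 /M, k = 3.10 /M/s)
    L + Z ⇌ J (K = 5800 /M, k = 250 /M/s)

The neighbouring flask is this flask with 0.25 mM of L, a quarter of the charge, time and all else held. The same reckoning takes ρ over unchanged, so it again says 1.02. The neighbour gives 1.05 at 30 min, again 0.0300 above ρ, with Q at 33.2 % and L at 32 % of its charge.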